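**Plan**

1. Target: (1S,3S)-1-[(12Z)-16-phenylhexadec-12-en-1-yl]cyclohex-4-ene-1,3-diol, one cyclohexene ring numbered C1 (tertiary carbinol bearing the chain), C2, C3 (CHOH), C4=C5, C6; the two hydroxyl groups are cis.
2. Enabling feature: C1 carries one oxygen and two ring CH2 groups (C2 and C6) that differ only beyond their first carbon, so C1 with its oxygen and both CH2 groups is a 2-alkyl-2-(chloromethyl)oxirane in latent form, with two electrophilic CH2 groups on one carbinol carbon.
3. Retrosynthesis: cut ring bond C3–C4 (alkenyl iodide plus aldehyde), then C2–C3 and C5–C6 (dithiane anion and silylacetylide onto the oxirane linchpin), then the oxirane (epoxidation of a 2-alkylallyl alcohol), the C1–chain bond (carbomagnesiation of propargyl alcohol) and the chain alkene (Wittig).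
4. Forward: the chain is built (steps 1–3) and attached to the future C1 (step 4); steps 5–6 give the chiral linchpin; step 7 joins both ring arms in one pot; steps 8–11 convert the arms into a (Z)-iodoalkene and an aldehyde; the only ring closes last (step 12).
5. Stereochemistry: C1 comes from the Sharpless epoxidation and is carried through by the order of the two openings; C3 is set in the ring closure, cis to the C1 hydroxyl; the chain (Z)-alkene comes from a lithium-free Wittig reaction and the ring (Z)-alkene from cis-hydroboration of an iodoalkyne.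

Key step: step 7

**Step 1**
Reactants: 1 12-bromododecan-1-ol
Product: 2 12-bromododecanal
Conditions: TEMPO (10 mol %), PhI(OAc)2 (1.1 equiv), CH2Cl2, rt
Reagents that add atoms: none
Why: TEMPO-catalysed alcohol oxidation with PhI(OAc)2 as terminal oxidant stops at the aldehyde and leaves the primary bromide untouched.

**Step 2**
Reactants: 3 1-bromo-4-phenylbutane
Product: 4 triphenyl(4-phenylbutyl)phosphonium bromide
Conditions: PPh3 (1.05 equiv), MeCN, reflux
Reagents that add atoms: triphenylphosphine, c1ccc(cc1)P(c1ccccc1)c1ccccc1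
Why: SN2 quaternisation of triphenylphosphine by an unhindered primary bromide.

**Step 3**
Reactants: 4 triphenyl(4-phenylbutyl)phosphonium bromide; 2 12-bromododecanal
Product: 6 [(4Z)-16-bromohexadec-4-en-1-yl]benzene, via triphenyl(4-phenylbutylidene)phosphorane 5 (not isolated)
Conditions: NaN(SiMe3)2 (1.0 equiv), THF, −78 °C; then 2, −78 °C → rt
Reagents that add atoms: none
Why: Wittig reaction of a non-stabilised ylide under lithium-free, kinetically controlled conditions should give the (Z)-alkene, the remote primary bromide being too slow an alkylating agent to compete at low temperature.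

**Step 4**
Reactants: 6 [(4Z)-16-bromohexadec-4-en-1-yl]benzene; 7 prop-2-yn-1-ol
Product: 10 2-[(12Z)-16-phenylhexadec-12-en-1-yl]prop-2-en-1-ol, via alkylmagnesium bromide 8 (not isolated), via alkenylmagnesium alkoxide 9 (not isolated)
Conditions: Mg, Et2O, reflux; then 7 (0.4 equiv), CuI (10 mol %), Et2O–toluene, −10 °C → rt; then 1 M HCl, 0 °C
Reagents that add atoms: none
Why: Copper-catalysed, alkoxide-directed carbomagnesiation of propargyl alcohol puts the alkyl group on the internal alkyne carbon and magnesium on the terminal one, so protonation of 9 gives the 2-substituted allylic alcohol; one equivalent of 8 is consumed by the hydroxyl proton.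

**Step 5**
Reactants: 10 2-[(12Z)-16-phenylhexadec-12-en-1-yl]prop-2-en-1-ol
Product: 11 {(2S)-2-[(12Z)-16-phenylhexadec-12-en-1-yl]oxiran-2-yl}methanol
Conditions: Ti(OiPr)4 (10 mol %), L-(+)-diethyl tartrate (12 mol %), t-BuOOH (2 equiv), 4 Å molecular sieves, CH2Cl2, −20 °C
Reagents that add atoms: tert-butyl hydroperoxide, CC(C)(C)OO
Why: Sharpless asymmetric epoxidation, in which the L-(+)-tartrate–titanium catalyst delivers oxygen to the allylic alcohol face that turns (E)-allylic alcohols into (2S,3S)-epoxy alcohols and here sets the quaternary centre (the future C1) as S, the isolated chain alkene being inert.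

**Step 6**
Reactants: 11 {(2S)-2-[(12Z)-16-phenylhexadec-12-en-1-yl]oxiran-2-yl}methanol
Product: 12 (2R)-2-(chloromethyl)-2-[(12Z)-16-phenylhexadec-12-en-1-yl]oxirane
Conditions: PPh3 (1.3 equiv), CCl4, NaHCO3, 65 °C
Reagents that add atoms: tetrachloromethane, ClC(Cl)(Cl)Cl
Why: Appel reaction, an SN2 displacement at the primary carbinol carbon that leaves the quaternary stereocentre untouched (S becomes R only because CH2Cl outranks the ring CH2), with NaHCO3 protecting the epoxide from acid-promoted opening.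

**Step 7**
Reactants: 12 (2R)-2-(chloromethyl)-2-[(12Z)-16-phenylhexadec-12-en-1-yl]oxirane; 13 1,3-dithiane; 14 ethynyltrimethylsilane
Product: 19 (2S,14Z)-1-(1,3-dithian-2-yl)-18-phenyl-2-[3-(trimethylsilyl)prop-2-yn-1-yl]octadec-14-en-2-ol, via 2-lithio-1,3-dithiane 15 (not isolated), via lithium chlorohydrin alkoxide 16 (not isolated), via dithianylmethyl epoxide 17 (not isolated), via lithium (trimethylsilyl)acetylide 18 (not isolated)
Conditions: 13 (1.0 equiv), n-BuLi (1.0 equiv), THF, −30 °C; 12 (1.05 equiv), −78 → −20 °C, then rt; cool to −78 °C; 18 [from 14 (2 equiv), n-BuLi (2 equiv), THF, −78 °C]; BF3·OEt2 (2 equiv), −78 °C; H2O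
Reagents that add atoms: none
Why: The anion 15 opens the oxirane of 12 by SN2 attack at its unsubstituted CH2 (C2–C3 bond) to give the tertiary alkoxide 16, which on warming displaces chloride from the neighbouring CH2Cl and so moves the oxirane onto the other arm (17); the acetylide 18, activated by BF3·OEt2, then opens 17 at its CH2 (C5–C6 bond). The closest known reaction type is the one-pot coupling of epichlorohydrin-type linchpins with a lithiated dithiane and then a second carbanion, combined here with BF3-mediated alkynylation of a 2,2-disubstituted epoxide. No ring of the target closes; the only ring formed is the transient oxirane of 17, by 3-exo-tet closure. No stereocentre is created: C1 keeps all four bonds, and since its two CH2 arms are told apart only by the order in which they are attacked, the R configuration of 12 becomes the S configuration of 19. The step requires that 15 attacks the epoxide and not the CH2Cl group (which would give the enantiomer), secured by ring strain against a hindered neopentyl-type chloride, and that 15 is consumed before 17 forms, secured by using 15 as the limiting reagent and keeping the mixture cold until the first opening is complete. The acetylide–BF3 pair is too weakly basic to deprotonate the dithiane and does not touch the chain alkene.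

**Step 8**
Reactants: 19 (2S,14Z)-1-(1,3-dithian-2-yl)-18-phenyl-2-[3-(trimethylsilyl)prop-2-yn-1-yl]octadec-14-en-2-ol
Product: 20 (2S,14Z)-1-(1,3-dithian-2-yl)-18-phenyl-2-(prop-2-yn-1-yl)octadec-14-en-2-ol
Conditions: K2CO3 (0.3 equiv), MeOH, rt
Reagents that add atoms: none
Why: Base-catalysed methanolysis of the alkynyl C–Si bond (protodesilylation), to which the dithiane, the tertiary alcohol and the chain alkene are inert.

**Step 9**
Reactants: 20 (2S,14Z)-1-(1,3-dithian-2-yl)-18-phenyl-2-(prop-2-yn-1-yl)octadec-14-en-2-ol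
Product: 22 (2S,14Z)-1-(1,3-dithian-2-yl)-2-(3-iodoprop-2-yn-1-yl)-18-phenyloctadec-14-en-2-ol, via dilithium alkynide alkoxide 21 (not isolated)
Conditions: n-BuLi (2.05 equiv), THF, −78 °C; I2 (1.05 equiv), −78 °C; aq Na2S2O3
Reagents that add atoms: iodine, II
Why: Deprotonation of the hydroxyl and the alkyne C–H followed by electrophilic iodination of the acetylide, which at −78 °C should be much faster than attack of iodine on the thioacetal sulfur or the chain alkene.

**Step 10**
Reactants: 22 (2S,14Z)-1-(1,3-dithian-2-yl)-2-(3-iodoprop-2-yn-1-yl)-18-phenyloctadec-14-en-2-ol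
Product: 24 (2S,14Z)-1-(1,3-dithian-2-yl)-2-[(2Z)-3-iodoprop-2-en-1-yl]-18-phenyloctadec-14-en-2-ol, via iodoalkenyl dicyclohexylborane 23 (not isolated)
Conditions: (c-C6H11)2BH (1.5 equiv, from BH3·SMe2 and cyclohexene), THF, 0 °C; then AcOH, 0 °C → rt; aq NaHCO3
Reagents that add atoms: none
Why: syn-Hydroboration of the 1-iodoalkyne by a hindered dialkylborane (boron on the iodine-bearing carbon) and protonolysis of the C–B bond with retention give the (Z)-iodoalkene, the internal chain alkene reacting much more slowly with this borane.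

**Step 11**
Reactants: 24 (2S,14Z)-1-(1,3-dithian-2-yl)-2-[(2Z)-3-iodoprop-2-en-1-yl]-18-phenyloctadec-14-en-2-ol
Product: 25 (3S,15Z)-3-hydroxy-3-[(2Z)-3-iodoprop-2-en-1-yl]-19-phenylnonadec-15-enal
Conditions: MeI (10 equiv), CaCO3, MeCN–H2O (9:1), 45 °C
Reagents that add atoms: water, O
Why: S-alkylative hydrolysis of the dithiane under buffered, non-oxidising conditions, chosen so that the alkenyl iodide, the chain alkene and the dehydration-prone β-hydroxy aldehyde survive.

**Step 12**
Reactants: 25 (3S,15Z)-3-hydroxy-3-[(2Z)-3-iodoprop-2-en-1-yl]-19-phenylnonadec-15-enal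
Product: 27 (1S,3S)-1-[(12Z)-16-phenylhexadec-12-en-1-yl]cyclohex-4-ene-1,3-diol, via alkenylchromium dichloride 26 (not isolated)
Conditions: CrCl2 (8 equiv), NiCl2 (0.1 equiv), degassed THF–DMF (4:1), 0.005 M, rt; aqueous work-up
Reagents that add atoms: none
Why: Intramolecular Nozaki–Hiyama–Kishi reaction (nickel-catalysed conversion of the (Z)-iodoalkene into 26 with retention of geometry, then six-membered ring closure onto the aldehyde at C3–C4), in which the free C1 hydroxyl and the aldehyde oxygen are expected to be held on the same trivalent chromium centre so that the new C3 hydroxyl forms cis to the C1 hydroxyl (C3 = S).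

**Compound list**

1 | 12-bromododecan-1-ol | OCCCCCCCCCCCCBr | starting material
2 | 12-bromododecanal | O=CCCCCCCCCCCCBr | intermediate
3 | 1-bromo-4-phenylbutane | BrCCCCc1ccccc1 | starting material
4 | triphenyl(4-phenylbutyl)phosphonium bromide | [Br-].c1ccccc1CCCC[P+](c1ccccc1)(c1ccccc1)c1ccccc1 | intermediate
5 | triphenyl(4-phenylbutylidene)phosphorane | c1ccccc1CCCC=P(c1ccccc1)(c1ccccc1)c1ccccc1 | intermediate
6 | [(4Z)-16-bromohexadec-4-en-1-yl]benzene | BrCCCCCCCCCCC/C=C\CCCc1ccccc1 | intermediate
7 | prop-2-yn-1-ol | C#CCO | starting material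
8 | [(12Z)-16-phenylhexadec-12-en-1-yl]magnesium bromide | Br[Mg]CCCCCCCCCCC/C=C\CCCc1ccccc1 | intermediate
9 | bromo[(1Z,14Z)-2-{[(bromomagnesio)oxy]methyl}-18-phenyloctadeca-1,14-dien-1-yl]magnesium | Br[Mg]/C=C(/CCCCCCCCCCC/C=C\CCCc1ccccc1)CO[Mg]Br | intermediate
10 | 2-[(12Z)-16-phenylhexadec-12-en-1-yl]prop-2-en-1-ol | C=C(CO)CCCCCCCCCCC/C=C\CCCc1ccccc1 | intermediate
11 | {(2S)-2-[(12Z)-16-phenylhexadec-12-en-1-yl]oxiran-2-yl}methanol | C1O[C@@]1(CCCCCCCCCCC/C=C\CCCc2ccccc2)CO | intermediate
12 | (2R)-2-(chloromethyl)-2-[(12Z)-16-phenylhexadec-12-en-1-yl]oxirane | C1O[C@@]1(CCCCCCCCCCC/C=C\CCCc2ccccc2)CCl | intermediate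
13 | 1,3-dithiane | C1CSCSC1 | starting material
14 | ethynyltrimethylsilane | C#C[Si](C)(C)C | starting material
15 | 2-lithio-1,3-dithiane | [Li]C1SCCCS1 | intermediate
16 | lithium (2R,14Z)-1-chloro-2-(1,3-dithian-2-ylmethyl)-18-phenyloctadec-14-en-2-olate | [Li]O[C@@](CC1SCCCS1)(CCCCCCCCCCC/C=C\CCCc1ccccc1)CCl | intermediate
17 | 2-({(2R)-2-[(12Z)-16-phenylhexadec-12-en-1-yl]oxiran-2-yl}methyl)-1,3-dithiane | C1O[C@@]1(CC2SCCCS2)CCCCCCCCCCC/C=C\CCCc3ccccc3 | intermediate
18 | lithium (trimethylsilyl)acetylide | [Li]C#C[Si](C)(C)C | intermediate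
19 | (2S,14Z)-1-(1,3-dithian-2-yl)-18-phenyl-2-[3-(trimethylsilyl)prop-2-yn-1-yl]octadec-14-en-2-ol | O[C@@](CC1SCCCS1)(CCCCCCCCCCC/C=C\CCCc1ccccc1)CC#C[Si](C)(C)C | intermediate
20 | (2S,14Z)-1-(1,3-dithian-2-yl)-18-phenyl-2-(prop-2-yn-1-yl)octadec-14-en-2-ol | O[C@@](CC1SCCCS1)(CCCCCCCCCCC/C=C\CCCc1ccccc1)CC#C | intermediate
21 | lithium (2S,14Z)-1-(1,3-dithian-2-yl)-2-(3-lithioprop-2-yn-1-yl)-18-phenyloctadec-14-en-2-olate | [Li]O[C@@](CC1SCCCS1)(CCCCCCCCCCC/C=C\CCCc1ccccc1)CC#C[Li] | intermediate
22 | (2S,14Z)-1-(1,3-dithian-2-yl)-2-(3-iodoprop-2-yn-1-yl)-18-phenyloctadec-14-en-2-ol | O[C@@](CC1SCCCS1)(CCCCCCCCCCC/C=C\CCCc1ccccc1)CC#CI | intermediate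
23 | (2S,14Z)-2-[(2Z)-3-(dicyclohexylboranyl)-3-iodoprop-2-en-1-yl]-1-(1,3-dithian-2-yl)-18-phenyloctadec-14-en-2-ol | O[C@@](CC1SCCCS1)(CCCCCCCCCCC/C=C\CCCc1ccccc1)C/C=C(\I)B(C1CCCCC1)C1CCCCC1 | intermediate
24 | (2S,14Z)-1-(1,3-dithian-2-yl)-2-[(2Z)-3-iodoprop-2-en-1-yl]-18-phenyloctadec-14-en-2-ol | O[C@@](CC1SCCCS1)(CCCCCCCCCCC/C=C\CCCc1ccccc1)C/C=C\I | intermediate
25 | (3S,15Z)-3-hydroxy-3-[(2Z)-3-iodoprop-2-en-1-yl]-19-phenylnonadec-15-enal | O[C@@](CC=O)(CCCCCCCCCCC/C=C\CCCc1ccccc1)C/C=C\I | intermediate
26 | dichloro[(1Z,4S,16Z)-4-hydroxy-4-(2-oxoethyl)-20-phenylicosa-1,16-dien-1-yl]chromium | O[C@@](CC=O)(CCCCCCCCCCC/C=C\CCCc1ccccc1)C/C=C\[Cr](Cl)Cl | intermediate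
27 | (1S,3S)-1-[(12Z)-16-phenylhexadec-12-en-1-yl]cyclohex-4-ene-1,3-diol | O[C@@H]1C=CC[C@@](O)(CCCCCCCCCCC/C=C\CCCc2ccccc2)C1 | target

**Totals**

Total step count: 12. Longest linear sequence: 11 steps (steps 1 and 3–12; step 2 is a side branch).

**Steps most likely to fail**

Step 12. The addition to the aldehyde may show poor facial selectivity, because the internal chromium bridge between the two oxygens may not compete with solvent coordination; the C3 epimer would then form in part or mainly. The fallback sets out from 25. The same ring closure is run without relying on its selectivity, and the epimer (1S,3R)-1-[(12Z)-16-phenylhexadec-12-en-1-yl]cyclohex-4-ene-1,3-diol F1 is separated by chromatography. Its secondary allylic hydroxyl is inverted by a Mitsunobu reaction (4-nitrobenzoic acid, PPh3, diisopropyl azodicarboxylate, toluene, 0 °C; the tertiary hydroxyl does not react) to give (1S,5S)-5-hydroxy-5-[(12Z)-16-phenylhexadec-12-en-1-yl]cyclohex-2-en-1-yl 4-nitrobenzoate F2. K2CO3 in MeOH cleaves the ester, and the route is rejoined at 27. C3 is then fixed by an SN2 inversion instead of in the C–C bond formation.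

Step 7. The dithiane anion may add a second time, to the relocated epoxide, if chloride displacement begins before the first opening is complete; the 2,2-disubstituted epoxide may also rearrange under the Lewis acid during alkynylation. The fallback sets out from 12 and separates the operations. Addition of 15 at −20 °C and a cold quench with aqueous NH4Cl give the neutral chlorohydrin (2R,14Z)-1-chloro-2-(1,3-dithian-2-ylmethyl)-18-phenyloctadec-14-en-2-ol F3. K2CO3 in MeOH closes it to the epoxide 17, which is isolated and opened without any Lewis acid by LiC≡CH·H2NCH2CH2NH2 in DMSO at rt. This gives the terminal alkyne directly, and the route is rejoined at 20.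

Step 9. Iodine may attack the thioacetal sulfur oxidatively, with partial loss of the dithiane. The fallback sets out from 19 and replaces the dithiane before any electrophilic iodine is used. PhI(OCOCF3)2 in MeOH gives the dimethyl acetal (3S,15Z)-1,1-dimethoxy-19-phenyl-3-[3-(trimethylsilyl)prop-2-yn-1-yl]nonadec-15-en-3-ol F4. N-Iodosuccinimide with catalytic AgNO3 in acetone converts the silylalkyne directly into (3S,15Z)-3-(3-iodoprop-2-yn-1-yl)-1,1-dimethoxy-19-phenylnonadec-15-en-3-ol F5. Hydroboration with dicyclohexylborane and protonolysis with AcOH, as in step 10, give (3S,15Z)-3-[(2Z)-3-iodoprop-2-en-1-yl]-1,1-dimethoxy-19-phenylnonadec-15-en-3-ol F6. Mild aqueous acid (oxalic acid, THF–H2O, rt) frees the aldehyde, and the route is rejoined at 25.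

**Further compounds**

F1 | step 12 | (1S,3R)-1-[(12Z)-16-phenylhexadec-12-en-1-yl]cyclohex-4-ene-1,3-diol | O[C@H]1C=CC[C@@](O)(CCCCCCCCCCC/C=C\CCCc2ccccc2)C1
F2 | step 12 | (1S,5S)-5-hydroxy-5-[(12Z)-16-phenylhexadec-12-en-1-yl]cyclohex-2-en-1-yl 4-nitrobenzoate | O=C(O[C@@H]1C=CC[C@@](O)(CCCCCCCCCCC/C=C\CCCc2ccccc2)C1)c1ccc(cc1)[N+](=O)[O-]
F3 | step 7 | (2R,14Z)-1-chloro-2-(1,3-dithian-2-ylmethyl)-18-phenyloctadec-14-en-2-ol | O[C@@](CC1SCCCS1)(CCCCCCCCCCC/C=C\CCCc1ccccc1)CCl
F4 | step 9 | (3S,15Z)-1,1-dimethoxy-19-phenyl-3-[3-(trimethylsilyl)prop-2-yn-1-yl]nonadec-15-en-3-ol | O[C@@](CC(OC)OC)(CCCCCCCCCCC/C=C\CCCc1ccccc1)CC#C[Si](C)(C)C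
F5 | step 9 | (3S,15Z)-3-(3-iodoprop-2-yn-1-yl)-1,1-dimethoxy-19-phenylnonadec-15-en-3-ol | O[C@@](CC(OC)OC)(CCCCCCCCCCC/C=C\CCCc1ccccc1)CC#CI
F6 | step 9 | (3S,15Z)-3-[(2Z)-3-iodoprop-2-en-1-yl]-1,1-dimethoxy-19-phenylnonadec-15-en-3-ol | O[C@@](CC(OC)OC)(CCCCCCCCCCC/C=C\CCCc1ccccc1)C/C=C\I
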